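**Strategy.** The molecule is cut at the internal hydroxybutyrate, the O–CH(CH3)–CH2–C(=O)–O unit that links the ring C carbinol oxygen to the ring A carboxyl. This unit is taken as (R)-propylene oxide plus carbon monoxide. In one operation, Co2(CO)8 catalysis forms its CH2–C(=O) bond and its ester bond to the ring C carbinol, and leaves its own hydroxyl free for the ring A acid. The precursor is the benzyl-protected ring C benzoate that already carries the terminal benzyl (R)-3-hydroxybutanoate on its carboxyl and has a free (R)-2-hydroxypropyl side chain. Ring A arrives as a dioxolane-masked, benzyl-protected acid; acid hydrolysis and one hydrogenolysis finish the synthesis.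

Key step: step 9

Remark: the SMILES fixes all four stereocenters as (R); the three carbinols that stem from an epoxide are each taken from (R)-propylene oxide opened at its CH2 carbon (configuration carried over), the terminal one from methyl (R)-3-hydroxybutanoate, and 3,5-bis(benzyloxy)benzyl bromide is taken as a purchased compound.

**Route**

Step 1
Reactants: 1 5-bromoresorcinol
Product: 2 1,3-bis(benzyloxy)-5-bromobenzene
Conditions: BnBr, K2CO3, DMF, rt→50 °C
Reagents that add atoms: benzyl bromide, BrCc1ccccc1
Why: Double Williamson etherification of the two phenols, to which the aryl bromide is inert.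

Step 2
Reactants: 2 1,3-bis(benzyloxy)-5-bromobenzene; 3 (R)-propylene oxide
Product: 5 (2R)-1-[3,5-bis(benzyloxy)phenyl]propan-2-ol, via aryl Grignard reagent 4 (not isolated)
Conditions: Mg, THF, 50 °C; then CuI (10 mol%), 3, −30→0 °C
Reagents that add atoms: none
Why: CuI-catalysed SN2 opening of a terminal epoxide by an aryl Grignard reagent takes place at the unsubstituted CH2, so the (R) center of 3 is carried unchanged into the carbinol and the benzyl ethers are untouched.

Step 3
Reactants: 5 (2R)-1-[3,5-bis(benzyloxy)phenyl]propan-2-ol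
Product: 6 {[(2R)-1-[3,5-bis(benzyloxy)phenyl]propan-2-yl]oxy}(tert-butyl)dimethylsilane
Conditions: TBSCl, imidazole, DMF, rt
Reagents that add atoms: tert-butyldimethylsilyl chloride, CC(C)(C)[Si](C)(C)Cl
Why: Imidazole-mediated silylation of a secondary alcohol gives an ether that withstands NBS and n-BuLi and can later be removed by buffered fluoride instead of base.

Step 4
Reactants: 6 the TBS ether
Product: 7 {[(2R)-1-[3,5-bis(benzyloxy)-2-bromophenyl]propan-2-yl]oxy}(tert-butyl)dimethylsilane
Conditions: NBS, MeCN, 0 °C
Reagents that add atoms: N-bromosuccinimide, O=C1CCC(=O)N1Br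
Why: Electrophilic aromatic bromination of the resorcinol diether goes para to one benzyloxy group and ortho to the other at the carbon next to the side chain, because the carbon between the two benzyloxy groups is shielded on both sides, as is usual for 5-alkylresorcinol diethers.

Step 5
Reactants: 7 the aryl bromide
Product: 9 2,4-bis(benzyloxy)-6-[(2R)-2-{[tert-butyl(dimethyl)silyl]oxy}propyl]benzoic acid, via aryllithium 8 (not isolated)
Conditions: n-BuLi, THF, −78 °C; CO2; then cold 0.5 M HCl to pH 3
Reagents that add atoms: carbon dioxide, O=C=O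
Why: Bromine–lithium exchange at −78 °C outruns deprotonation of the benzylic ether CH2 groups, and carboxylation of the aryllithium gives the benzoic acid directly with the silyl ether intact.

Step 6
Reactants: 10 methyl (R)-3-hydroxybutanoate
Product: 11 benzyl (3R)-3-hydroxybutanoate
Conditions: BnOH (5 equiv), Ti(OiPr)4 (10 mol%), 100 °C, MeOH distilled off
Reagents that add atoms: benzyl alcohol, OCc1ccccc1
Why: Ti(OiPr)4-catalysed transesterification runs under neutral conditions that neither dehydrate nor racemise a β-hydroxy ester, and removal of methanol drives it to the benzyl ester with the (R) center untouched.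

Step 7
Reactants: 9 the ring C acid; 11 benzyl (3R)-3-hydroxybutanoate
Product: 13 benzyl (3R)-3-({2,4-bis(benzyloxy)-6-[(2R)-2-{[tert-butyl(dimethyl)silyl]oxy}propyl]benzoyl}oxy)butanoate, via acid chloride 12 (not isolated)
Conditions: Me2C=C(Cl)NMe2, CH2Cl2, 0 °C→rt; then 11, pyridine, DMAP, CH2Cl2, 0 °C→rt
Reagents that add atoms: none
Why: The neutral chloroenamine (Ghosez reagent) converts the hindered acid into its chloride without HCl, and DMAP-catalysed acylation of the secondary alcohol then forms the aryl ester with retention, since no bond to the carbinol carbon is broken.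

Step 8
Reactants: 13 the silyl-protected ring C diester
Product: 14 benzyl (3R)-3-({2,4-bis(benzyloxy)-6-[(2R)-2-hydroxypropyl]benzoyl}oxy)butanoate (ring C fragment with free (R)-carbinol and terminal benzyl hydroxybutyrate)
Conditions: HF·pyridine, pyridine, THF, 0 °C→rt; product used at once
Reagents that add atoms: none
Why: Fluoride-mediated desilylation in a pyridine-buffered, weakly acidic medium frees the carbinol without forming its alkoxide, the species that would close onto the neighbouring aryl ester, while both esters and the benzyl ethers are inert to HF·pyridine.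

Step 9
Reactants: 14 the ring C carbinol; 3 (R)-propylene oxide; 15 carbon monoxide
Product: 16 benzyl (3R)-3-{[2,4-bis(benzyloxy)-6-{(2R)-2-[(3R)-3-hydroxybutanoyloxy]propyl}benzoyl]oxy}butanoate (ring C triester with free hydroxyl on the new internal hydroxybutyrate)
Conditions: Co2(CO)8 (10 mol%), 3-hydroxypyridine (20 mol%), CO (40 bar), THF (1 M in 14), 55 °C; 3 (1.0 equiv) fed in portions, run stopped before 14 is used up, unreacted 14 recovered
Reagents that add atoms: none
Why: 3-Hydroxypyridine disproportionates Co2(CO)8 to the Co(CO)4− anion, which opens the hydrogen-bond-activated epoxide 3 at its CH2 carbon; CO inserts into the cobalt–alkyl bond, and the β-hydroxyacyl–Co(CO)4 species is cleaved by the carbinol of 14 with 3-hydroxypyridine relaying proton and acyl group, which returns the anion. The reaction type is the Co2(CO)8-catalysed alkoxycarbonylation of terminal epoxides to β-hydroxy esters, established with simple alcohols in excess; using one equivalent of a hindered secondary alcohol extends the stoichiometry, not the mechanism, and is the untested part. No ring is closed and no stereocenter is created: the methyl-bearing carbon of 3 is never touched and arrives as the (R) carbinol of the new hydroxybutyrate, while the two (R) centers of 14 are spectators. Two selectivities are needed: attack at CH2 and not CH of the epoxide, which the methyl group enforces sterically, and capture of the acyl species by the carbinol of 14 and not by the β-hydroxyl of the product or of the acyl species itself. The second should be favoured because a β-hydroxy ester hydroxyl is inductively deactivated and hydrogen-bonded to its own carbonyl, and because 14 is kept concentrated while 3 is fed slowly. The neutral medium never generates the alkoxide of 14, so closure onto the neighbouring aryl ester is not triggered.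

Step 10
Reactants: 17 1,3-dithiane; 3 (R)-propylene oxide
Product: 19 (2R)-1-(1,3-dithian-2-yl)propan-2-ol, via 2-lithio-1,3-dithiane 18 (not isolated)
Conditions: n-BuLi, THF, −30 °C; then 3, −30→0 °C; H2O
Reagents that add atoms: none
Why: Corey–Seebach alkylation in which the lithiated dithiane opens the epoxide at CH2 by SN2, so the (R) center of 3 becomes the (R) carbinol of the later ring A side chain.

Step 11
Reactants: 19 (2R)-1-(1,3-dithian-2-yl)propan-2-ol
Product: 20 2-[(2R)-2-(benzyloxy)propyl]-1,3-dithiane
Conditions: NaH, BnBr, n-Bu4NI (cat.), THF, 0 °C→rt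
Reagents that add atoms: benzyl bromide, BrCc1ccccc1
Why: Williamson benzylation of the sodium alkoxide, to which the dithiane is inert, installs an ether that will fall in the final hydrogenolysis together with all other benzyl groups.

Step 12
Reactants: 20 2-[(2R)-2-(benzyloxy)propyl]-1,3-dithiane; 21 3,5-bis(benzyloxy)benzyl bromide
Product: 23 2-[3,5-bis(benzyloxy)benzyl]-2-[(2R)-2-(benzyloxy)propyl]-1,3-dithiane, via lithiated dithiane 22 (not isolated)
Conditions: n-BuLi, THF, −30 °C, 2 h; then 21, −78 °C→rt
Reagents that add atoms: none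
Why: Second Corey–Seebach alkylation, in which the 2-alkyl dithiane is lithiated at C2 (the benzyloxy group is not on the adjacent carbon, so β-elimination is not possible) and the anion displaces the reactive benzylic bromide.

Step 13
Reactants: 23 the 2,2-disubstituted dithiane
Product: 24 (4R)-4-(benzyloxy)-1-[3,5-bis(benzyloxy)phenyl]pentan-2-one
Conditions: MeI, CaCO3, MeCN/H2O (9:1), 45 °C
Reagents that add atoms: water, O
Why: S-Methylation turns the dithiane into a sulfonium leaving group and water hydrolyses it to the ketone under CaCO3 buffering, with no oxidant or halogenating agent that could attack the electron-rich ring or the β-benzyloxy ketone.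

Step 14
Reactants: 24 the ketone
Product: 25 2-[3,5-bis(benzyloxy)benzyl]-2-[(2R)-2-(benzyloxy)propyl]-1,3-dioxolane
Conditions: (TMSOCH2)2, TMSOTf (5 mol%), CH2Cl2, −78→−20 °C; pyridine quench
Reagents that add atoms: 1,2-bis(trimethylsilyloxy)ethane, C[Si](C)(C)OCCO[Si](C)(C)C
Why: Noyori ketalisation with the bis-silyl ether of ethylene glycol works at low temperature under aprotic conditions, so the dioxolane forms without acid-induced loss of benzyl alcohol from the β-position.

Step 15
Reactants: 25 the dioxolane
Product: 26 2-[3,5-bis(benzyloxy)-2-bromobenzyl]-2-[(2R)-2-(benzyloxy)propyl]-1,3-dioxolane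
Conditions: NBS, MeCN, 0 °C
Reagents that add atoms: N-bromosuccinimide, O=C1CCC(=O)N1Br
Why: The same electrophilic bromination as in step 4, directed by the two benzyloxy groups to the ring carbon next to the side chain, with dioxolane and ethers inert to NBS.

Step 16
Reactants: 26 the aryl bromide
Product: 28 2,4-bis(benzyloxy)-6-({2-[(2R)-2-(benzyloxy)propyl]-1,3-dioxolan-2-yl}methyl)benzoic acid (protected ring A acid), via aryllithium 27 (not isolated)
Conditions: n-BuLi, THF, −78 °C; CO2; then cold 0.5 M HCl to pH 3–4
Reagents that add atoms: carbon dioxide, O=C=O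
Why: Bromine–lithium exchange and carboxylation as in step 5, with the dioxolane keeping the ketone away from the organolithium and surviving the brief cold acidification.

Step 17
Reactants: 28 the protected ring A acid; 16 the ring C triester with free hydroxyl
Product: 30 fully protected tetraester (16 acylated at its free hydroxyl by the 2,4-bis(benzyloxy)-6-({2-[(2R)-2-(benzyloxy)propyl]-1,3-dioxolan-2-yl}methyl)benzoyl group), via acid chloride 29 (not isolated)
Conditions: Me2C=C(Cl)NMe2, CH2Cl2, 0 °C→rt; then 16, pyridine, DMAP, CH2Cl2, rt→35 °C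
Reagents that add atoms: none
Why: DMAP-catalysed acylation of the secondary β-hydroxy ester hydroxyl by an aroyl chloride made under neutral conditions, in which the dioxolane stays closed and blocks enol-lactonisation of the activated acid to an isocoumarin, and the (R) carbinol is acylated with retention.

Step 18
Reactants: 30 the fully protected tetraester
Product: 31 hexabenzyl keto tetraester (as 30, with the dioxolane replaced by the free ketone; ring A side chain (4R)-4-(benzyloxy)-2-oxopentyl)
Conditions: 2 M HCl/THF (1:4), rt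
Reagents that add atoms: water, O
Why: Acid-catalysed ketal hydrolysis under dilute aqueous conditions that leave alkyl and aryl esters and benzyl ethers intact, run while every hydroxyl is still benzylated so that the product stays easy to purify and the last step can be a neutral one.

Step 19
Reactants: 31 the hexabenzyl keto tetraester
Product: 32 Hansforester I
Conditions: H2 (1 atm), Pd(OH)2/C, EtOAc/THF, rt
Reagents that add atoms: none
Why: Catalytic hydrogenolysis should cleave the four aryl benzyl ethers, the alkyl benzyl ether and the benzyl ester in one neutral operation, while the esters at non-benzylic secondary carbons, the dialkyl ketone and all four stereocenters are untouched.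

**Compound list**

1 | 5-bromoresorcinol | Oc1cc(O)cc(Br)c1 | starting material
2 | 1,3-bis(benzyloxy)-5-bromobenzene | Brc1cc(OCc2ccccc2)cc(OCc2ccccc2)c1 | intermediate
3 | (R)-propylene oxide | C[C@@H]1CO1 | starting material
4 | [3,5-bis(benzyloxy)phenyl]magnesium bromide | Br[Mg]c1cc(OCc2ccccc2)cc(OCc2ccccc2)c1 | intermediate
5 | (2R)-1-[3,5-bis(benzyloxy)phenyl]propan-2-ol | C[C@@H](O)Cc1cc(OCc2ccccc2)cc(OCc2ccccc2)c1 | intermediate
6 | {[(2R)-1-[3,5-bis(benzyloxy)phenyl]propan-2-yl]oxy}(tert-butyl)dimethylsilane | C[C@H](Cc1cc(OCc2ccccc2)cc(OCc2ccccc2)c1)O[Si](C)(C)C(C)(C)C | intermediate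
7 | {[(2R)-1-[3,5-bis(benzyloxy)-2-bromophenyl]propan-2-yl]oxy}(tert-butyl)dimethylsilane | C[C@H](Cc1cc(OCc2ccccc2)cc(OCc2ccccc2)c1Br)O[Si](C)(C)C(C)(C)C | intermediate
8 | {2,4-bis(benzyloxy)-6-[(2R)-2-{[tert-butyl(dimethyl)silyl]oxy}propyl]phenyl}lithium | C[C@H](Cc1cc(OCc2ccccc2)cc(OCc2ccccc2)c1[Li])O[Si](C)(C)C(C)(C)C | intermediate
9 | 2,4-bis(benzyloxy)-6-[(2R)-2-{[tert-butyl(dimethyl)silyl]oxy}propyl]benzoic acid | C[C@H](Cc1cc(OCc2ccccc2)cc(OCc2ccccc2)c1C(=O)O)O[Si](C)(C)C(C)(C)C | intermediate
10 | methyl (R)-3-hydroxybutanoate | C[C@@H](O)CC(=O)OC | starting material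
11 | benzyl (3R)-3-hydroxybutanoate | C[C@@H](O)CC(=O)OCc1ccccc1 | intermediate
12 | 2,4-bis(benzyloxy)-6-[(2R)-2-{[tert-butyl(dimethyl)silyl]oxy}propyl]benzoyl chloride | C[C@H](Cc1cc(OCc2ccccc2)cc(OCc2ccccc2)c1C(Cl)=O)O[Si](C)(C)C(C)(C)C | intermediate
13 | benzyl (3R)-3-({2,4-bis(benzyloxy)-6-[(2R)-2-{[tert-butyl(dimethyl)silyl]oxy}propyl]benzoyl}oxy)butanoate | C[C@H](Cc1cc(OCc2ccccc2)cc(OCc2ccccc2)c1C(=O)O[C@H](C)CC(=O)OCc1ccccc1)O[Si](C)(C)C(C)(C)C | intermediate
14 | benzyl (3R)-3-({2,4-bis(benzyloxy)-6-[(2R)-2-hydroxypropyl]benzoyl}oxy)butanoate | C[C@@H](O)Cc1cc(OCc2ccccc2)cc(OCc2ccccc2)c1C(=O)O[C@H](C)CC(=O)OCc1ccccc1 | intermediate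
15 | carbon monoxide | [C-]#[O+] | starting material
16 | benzyl (3R)-3-{[2,4-bis(benzyloxy)-6-{(2R)-2-[(3R)-3-hydroxybutanoyloxy]propyl}benzoyl]oxy}butanoate | C[C@H](Cc1cc(OCc2ccccc2)cc(OCc2ccccc2)c1C(=O)O[C@H](C)CC(=O)OCc1ccccc1)OC(=O)C[C@@H](C)O | intermediate
17 | 1,3-dithiane | C1CSCSC1 | starting material
18 | 2-lithio-1,3-dithiane | [Li]C1SCCCS1 | intermediate
19 | (2R)-1-(1,3-dithian-2-yl)propan-2-ol | C[C@@H](O)CC1SCCCS1 | intermediate
20 | 2-[(2R)-2-(benzyloxy)propyl]-1,3-dithiane | C[C@H](CC1SCCCS1)OCc1ccccc1 | intermediate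
21 | 3,5-bis(benzyloxy)benzyl bromide | BrCc1cc(OCc2ccccc2)cc(OCc2ccccc2)c1 | starting material
22 | 2-lithio-2-[(2R)-2-(benzyloxy)propyl]-1,3-dithiane | C[C@H](CC1([Li])SCCCS1)OCc1ccccc1 | intermediate
23 | 2-[3,5-bis(benzyloxy)benzyl]-2-[(2R)-2-(benzyloxy)propyl]-1,3-dithiane | C[C@H](CC1(Cc2cc(OCc3ccccc3)cc(OCc3ccccc3)c2)SCCCS1)OCc1ccccc1 | intermediate
24 | (4R)-4-(benzyloxy)-1-[3,5-bis(benzyloxy)phenyl]pentan-2-one | C[C@H](CC(=O)Cc1cc(OCc2ccccc2)cc(OCc2ccccc2)c1)OCc1ccccc1 | intermediate
25 | 2-[3,5-bis(benzyloxy)benzyl]-2-[(2R)-2-(benzyloxy)propyl]-1,3-dioxolane | C[C@H](CC1(Cc2cc(OCc3ccccc3)cc(OCc3ccccc3)c2)OCCO1)OCc1ccccc1 | intermediate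
26 | 2-[3,5-bis(benzyloxy)-2-bromobenzyl]-2-[(2R)-2-(benzyloxy)propyl]-1,3-dioxolane | C[C@H](CC1(Cc2cc(OCc3ccccc3)cc(OCc3ccccc3)c2Br)OCCO1)OCc1ccccc1 | intermediate
27 | {2,4-bis(benzyloxy)-6-({2-[(2R)-2-(benzyloxy)propyl]-1,3-dioxolan-2-yl}methyl)phenyl}lithium | C[C@H](CC1(Cc2cc(OCc3ccccc3)cc(OCc3ccccc3)c2[Li])OCCO1)OCc1ccccc1 | intermediate
28 | 2,4-bis(benzyloxy)-6-({2-[(2R)-2-(benzyloxy)propyl]-1,3-dioxolan-2-yl}methyl)benzoic acid | C[C@H](CC1(Cc2cc(OCc3ccccc3)cc(OCc3ccccc3)c2C(=O)O)OCCO1)OCc1ccccc1 | intermediate
29 | 2,4-bis(benzyloxy)-6-({2-[(2R)-2-(benzyloxy)propyl]-1,3-dioxolan-2-yl}methyl)benzoyl chloride | C[C@H](CC1(Cc2cc(OCc3ccccc3)cc(OCc3ccccc3)c2C(Cl)=O)OCCO1)OCc1ccccc1 | intermediate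
30 | fully protected tetraester: 16 acylated at its hydroxyl by the acyl group of 28 | C[C@H](Cc1cc(OCc2ccccc2)cc(OCc2ccccc2)c1C(=O)O[C@H](C)CC(=O)OCc1ccccc1)OC(=O)C[C@@H](C)OC(=O)c1c(OCc2ccccc2)cc(OCc2ccccc2)cc1CC1(C[C@@H](C)OCc2ccccc2)OCCO1 | intermediate
31 | hexabenzyl keto tetraester: 30 with the dioxolane hydrolysed to the ketone | C[C@H](Cc1cc(OCc2ccccc2)cc(OCc2ccccc2)c1C(=O)O[C@H](C)CC(=O)OCc1ccccc1)OC(=O)C[C@@H](C)OC(=O)c1c(OCc2ccccc2)cc(OCc2ccccc2)cc1CC(=O)C[C@@H](C)OCc1ccccc1 | intermediate
32 | Hansforester I | C[C@H](Cc1cc(O)cc(O)c1C(=O)O[C@H](C)CC(=O)O)OC(=O)C[C@@H](C)OC(=O)c1c(O)cc(O)cc1CC(=O)C[C@@H](C)O | target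

**Step count and risks**

Total step count: 19. Longest linear sequence: 11 steps (steps 1–5, 7–9, 17–19).

Steps most likely to fail:

1. Step 9. The hindered carbinol of 14 may capture the acyl–Co(CO)4 intermediate too slowly. The β-hydroxyl of the product would then take up further epoxide and CO (chain growth), or the acyl intermediate would close on its own hydroxyl. On prolonged heating the carbinol of 14 could also close onto its aryl ester. Fallback by known acylation, setting out from 14 (with 10) and returning at 16: silylation of 10 (TBSCl, imidazole, DMF) should give methyl (3R)-3-{[tert-butyl(dimethyl)silyl]oxy}butanoate F1. LiOH in aqueous THF should then give (3R)-3-{[tert-butyl(dimethyl)silyl]oxy}butanoic acid F2. Steglich esterification of the carbinol of 14 with F2 (DCC, catalytic DMAP, CH2Cl2, 0 °C) should give benzyl (3R)-3-{[2,4-bis(benzyloxy)-6-{(2R)-2-[((3R)-3-{[tert-butyl(dimethyl)silyl]oxy}butanoyl)oxy]propyl}benzoyl]oxy}butanoate F3. HF·pyridine as in step 8 should then release 16.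

2. Step 17. Acyl transfer from the di-ortho-substituted aroyl chloride to a β-hydroxy ester hydroxyl may be slow. That would leave time for a dioxolane oxygen to attack the activated carbonyl, or for base to expel the new aroyloxy group from the β-position. Fallback that activates the alcohol instead of the acid, setting out from 14 and returning at 30: the carbonylation of step 9 is run with (S)-propylene oxide (purchased, C[C@H]1CO1) to give benzyl (3R)-3-{[2,4-bis(benzyloxy)-6-{(2R)-2-[(3S)-3-hydroxybutanoyloxy]propyl}benzoyl]oxy}butanoate F4. A Mitsunobu reaction of F4 with acid 28 (PPh3, DIAD, toluene, 0 °C→rt) should then form the aryl ester with inversion to the (R) configuration and give 30. Hindered benzoic acids are good partners here because the carboxylate attacks as nucleophile.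

3. Step 7. Slow acylation by the hindered aroyl chloride could allow the neighbouring silyl ether oxygen to close onto the acyl chloride with loss of the silyl group, or allow base-induced elimination in the β-acyloxy ester. Fallback without acyl activation, setting out from 9 and returning at 13: purchased methyl (S)-3-hydroxybutanoate is transesterified as in step 6 to benzyl (3S)-3-hydroxybutanoate F5. A Mitsunobu reaction of F5 with acid 9 (PPh3, DIAD, toluene, 0 °C→rt) should then give 13 with inversion at the carbinol carbon.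

Further compounds
F1 | step 9 | methyl (3R)-3-{[tert-butyl(dimethyl)silyl]oxy}butanoate | C[C@H](CC(=O)OC)O[Si](C)(C)C(C)(C)C
F2 | step 9 | (3R)-3-{[tert-butyl(dimethyl)silyl]oxy}butanoic acid | C[C@H](CC(=O)O)O[Si](C)(C)C(C)(C)C
F3 | step 9 | benzyl (3R)-3-{[2,4-bis(benzyloxy)-6-{(2R)-2-[((3R)-3-{[tert-butyl(dimethyl)silyl]oxy}butanoyl)oxy]propyl}benzoyl]oxy}butanoate | C[C@H](Cc1cc(OCc2ccccc2)cc(OCc2ccccc2)c1C(=O)O[C@H](C)CC(=O)OCc1ccccc1)OC(=O)C[C@@H](C)O[Si](C)(C)C(C)(C)C
F4 | step 17 | benzyl (3R)-3-{[2,4-bis(benzyloxy)-6-{(2R)-2-[(3S)-3-hydroxybutanoyloxy]propyl}benzoyl]oxy}butanoate | C[C@H](Cc1cc(OCc2ccccc2)cc(OCc2ccccc2)c1C(=O)O[C@H](C)CC(=O)OCc1ccccc1)OC(=O)C[C@H](C)O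
F5 | step 7 | benzyl (3S)-3-hydroxybutanoate | C[C@H](O)CC(=O)OCc1ccccc1
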